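The strategy rests on the C1–C9a bond of the cyclohexenone (C1–C4, C4a, C9a). The homoallylic ketone array O=C2–C1–C9a–C9=C8, which spans the six-membered ring and the cycloheptene, is the retron of an allyl vinyl ether. The carbocycle is therefore traced back to a cis-fused 2-methylene-dihydropyran in which an oxygen atom holds the place of C1. A Lewis-acid-mediated [1,3] oxygen-to-carbon shift (Ferrier-type ring transposition) should close the six-membered ring as the last ring, relay C4a and the C9a–O bond into the C9a stereocentre, and unveil the C2 ketone, the C3=C4 enone and the C8=C9 alkene in one operation. The precursor comes from eucarvone through an unsaturated δ-lactone.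

Key step: step 11

Remark: atoms carry the benzo[7]annulene locants of the target throughout (C5 = CMe2, C6 and C7 bear oxygen, C8=C9); β is the face of the C7 oxygen of the target, α the opposite face; eucarvone is taken as a purchasable compound.

Step 1
Reactants: 1 angelic acid
Product: 2 angelyl alcohol, (2Z)-2-methylbut-2-en-1-ol
Conditions: LiAlH4, Et2O, 0 °C to rt; then H2O, aq NaOH
Reagents that add atoms: none
Why: LiAlH4 reduces the carboxylic acid to the primary allylic alcohol by 1,2-hydride addition without touching or isomerising the trisubstituted (Z)-alkene (hydride reduction of a carboxylic acid).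

Step 2
Reactants: 2 angelyl alcohol
Product: 3 [(2S,3R)-2,3-dimethyloxiran-2-yl]methanol
Conditions: Ti(OiPr)4 (10 mol %), L-(+)-diethyl tartrate (12 mol %), t-BuOOH, 4 Å MS, CH2Cl2, −20 °C
Reagents that add atoms: tert-butyl hydroperoxide, CC(C)(C)OO
Why: Sharpless asymmetric epoxidation, in which the L-(+)-tartrate catalyst should deliver the peroxide oxygen to the alkene face that gives the (2S,3R)-epoxy alcohol, the Z geometry fixing the two methyl groups trans.

Step 3
Reactants: 3 epoxy alcohol
Product: 4 (2R,3R)-2,3-dimethyloxirane-2-carboxylic acid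
Conditions: RuCl3·xH2O (2 mol %), NaIO4, CCl4/MeCN/H2O, rt
Reagents that add atoms: sodium periodate, [Na+].[O-]I(=O)(=O)=O; water, O
Why: catalytic RuO4 (from RuCl3 and periodate) oxidises the primary alcohol through the aldehyde hydrate to the acid and leaves the oxirane and both stereocentres untouched (C2 becomes R only through the change in priorities).

Step 4
Reactants: 5 eucarvone
Product: 6 (1S,7R)-3,6,6-trimethyl-8-oxabicyclo[5.1.0]oct-2-en-4-one
Conditions: (S,S)-(salen)MnCl (4 mol %; salen = N,N'-bis(3,5-di-tert-butylsalicylidene)cyclohexane-1,2-diamine dianion), 4-phenylpyridine N-oxide (20 mol %), aq NaOCl (pH 11.3), CH2Cl2, 0 °C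
Reagents that add atoms: sodium hypochlorite, [Na+].[O-]Cl
Why: Jacobsen–Katsuki epoxidation of the cis-disubstituted, diene-conjugated γ,δ-alkene (the α,β-alkene is electron-poor and trisubstituted), the (S,S)-catalyst being expected to give the (1S,7R)-oxirane by analogy with 2,2-dimethylchromenes, which share the conjugated cis-alkene next to a CMe2 group.

Step 5
Reactants: 6 epoxy enone
Product: 7 (4R,5R)-4,5-dihydroxy-2,6,6-trimethylcyclohept-2-en-1-one
Conditions: HClO4 (5 mol %), THF/H2O, 0 °C to rt
Reagents that add atoms: water, O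
Why: acid-catalysed anti opening of the vinyl epoxide, in which water should attack the allylic C7 in an SN2 manner with inversion because C6 is neopentylic, giving the trans-diol with the C7 oxygen β and the C6 oxygen α.

Step 6
Reactants: 7 trans-diol
Product: 8 disiloxane-bridged diol ketone
Conditions: 1,3-dichloro-1,1,3,3-tetraisopropyldisiloxane, imidazole, DMAP (cat.), DMF, rt to 40 °C
Reagents that add atoms: 1,3-dichloro-1,1,3,3-tetraisopropyldisiloxane, CC(C)[Si](Cl)(C(C)C)O[Si](Cl)(C(C)C)C(C)C
Why: silylation with a bifunctional chlorosilane, which should react first at the less hindered allylic C7 hydroxyl and then close on the neopentylic C6 hydroxyl, giving a seven-membered disiloxane that holds both oxygens pseudo-equatorial and survives enolate, titanium-carbene and Lewis-acid conditions.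

Step 7
Reactants: 8 disiloxane-bridged ketone; 9 methyl 2-(bromomethyl)prop-2-enoate
Product: 11 C4a-allylated ketone (side chain β), via lithium enolate 10 (not isolated)
Conditions: LiN(iPr)2 (LDA), THF, −78 °C; then 9, −78 to −40 °C; aq NH4Cl at −78 °C
Reagents that add atoms: none
Why: kinetic deprotonation at C4a (the only enolisable position) and SN2'-type enolate alkylation; with the disiloxane holding the oxygens pseudo-equatorial, the α-methyl on C5 should be pseudo-axial, so the electrophile should enter C4a from the β face, trans to the C6 oxygen.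

Step 8
Reactants: 11 C4a-allylated ketone
Product: 13 cis-fused α-methylene δ-lactone, via 9aβ-hydroxy ester 12 (not isolated)
Conditions: NaBH4, CeCl3·7H2O, MeOH, −78 to −20 °C; then PPTS (cat.), toluene, 60 °C
Reagents that add atoms: none
Why: Luche 1,2-reduction of the enone, in which hydride should approach C9a anti to the C4a side chain to give the 9aβ-alcohol, which then lactonises onto the methyl ester to the cis-fused δ-lactone.

Step 9
Reactants: 13 α-methylene lactone
Product: 14 cis-fused α-methyl-α,β-unsaturated δ-lactone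
Conditions: RhCl3·3H2O (5 mol %), EtOH, 75 °C
Reagents that add atoms: none
Why: rhodium-hydride-mediated alkene isomerisation (hydrometalation then β-hydride elimination) should move the exocyclic alkene into the ring to the more stable trisubstituted, conjugated C3=C4 position without touching a stereocentre.

Step 10
Reactants: 14 unsaturated lactone
Product: 15 cis-fused 2-methylene-2H-pyran (cyclic allyl dienyl ether)
Conditions: Cp2TiMe2, toluene (1 % pyridine), 65 °C, dark
Reagents that add atoms: dimethyltitanocene, C[Ti](C)(C1C=CC=C1)C1C=CC=C1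
Why: Petasis methylenation, in which thermally generated Cp2Ti=CH2 adds to the lactone carbonyl and the oxatitanacyclobutane collapses to the exocyclic enol ether under non-acidic conditions that the acid-labile dienol ether tolerates.

Step 11
Reactants: 15 cyclic allyl dienyl ether
Product: 17 disiloxane-protected bicyclic enone, via allyl cation–aluminium dienolate ion pair 16 (not isolated)
Conditions: Me2AlCl (1.2 equiv), CH2Cl2, −78 to −30 °C; then aq KNaC4H4O6 (potassium sodium tartrate)
Reagents that add atoms: none
Why: Me2AlCl should coordinate the enol-ether oxygen and heterolyse the allylic C9a–O bond to a contact ion pair (cycloheptenyl cation C9a–C9–C8 and an aluminium 2-oxydienolate tethered through C4=C3), which recombines through the enolate carbon C1 at C9a, a net [1,3] oxygen-to-carbon shift that turns the dihydropyran into the carbocycle. The closest known reaction types are the Ferrier and Petasis–Ferrier carbocyclisations of cyclic enol ethers and the Lewis-acid-mediated [1,3] rearrangement of allyl vinyl ethers. The six-membered ring closes in a 6-(enolendo)-exo-trig mode, C1 taking the place that the ring oxygen held. The new stereocentre C9a is controlled by C4a through the short tether and by collapse of the ion pair on the β face from which the oxygen departed, so the cis fusion of the lactone should be carried over with retention. The step needs attack at C9a and not at C8 (the [3,3] mode, which would give a bridged eight-membered ketone); the smaller ring, the strain of the bridged alternative and the β-silyloxy group on C7 next to C8 should secure this. The enone C2(=O)–C3(Me)=C4 appears directly because the C3=C4 alkene of the lactone is the vinyl group of the dienolate.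

Step 12
Reactants: 17 protected bicyclic enone
Product: 18 (4aS,6R,7R,9aR)-6,7-dihydroxy-3,5,5,9-tetramethyl-1,4a,5,6,7,9a-hexahydro-2H-benzo[7]annulen-2-one
Conditions: HF·pyridine, pyridine/THF, 0 °C to rt
Reagents that add atoms: none
Why: fluoride-mediated desilylation cleaves both Si–O bonds, the buffered acidic reagent avoiding base-induced γ-deprotonation and epimerisation at C4a.

Step 13
Reactants: 18 diol; 1 angelic acid
Product: 20 C7 mono-angelate, via angelic mixed anhydride 19 (not isolated)
Conditions: 1, 2,4,6-trichlorobenzoyl chloride, Et3N, toluene, rt; then 18, toluene, 75 °C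
Reagents that add atoms: none
Why: mixed-anhydride (Yamaguchi-type) esterification without a nucleophilic catalyst should keep the Z geometry of the angelate, and the allylic C7 hydroxyl should react selectively because the C6 hydroxyl is neopentylic.

Step 14
Reactants: 20 C7 mono-angelate; 4 (2R,3R)-epoxy acid
Product: 22 target diester, via epoxy-acid mixed anhydride 21 (not isolated)
Conditions: 4, 2,4,6-trichlorobenzoyl chloride, Et3N, THF, rt; then 20, DMAP, toluene, 50 °C
Reagents that add atoms: none
Why: Yamaguchi esterification, in which DMAP should transfer the epoxy acyl group from the less hindered carbonyl of the mixed anhydride to the hindered C6 hydroxyl without touching any stereocentre.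

Compound list
1 | angelic acid, (2Z)-2-methylbut-2-enoic acid | C/C=C(/C)C(=O)O | starting material
2 | angelyl alcohol, (2Z)-2-methylbut-2-en-1-ol | C/C=C(/C)CO | intermediate
3 | [(2S,3R)-2,3-dimethyloxiran-2-yl]methanol (methyl groups trans) | OC[C@]1(C)O[C@@H]1C | intermediate
4 | (2R,3R)-2,3-dimethyloxirane-2-carboxylic acid (epoxyangelic acid, methyl groups trans) | OC(=O)[C@]1(C)O[C@@H]1C | intermediate
5 | eucarvone, 2,6,6-trimethylcyclohepta-2,4-dien-1-one | CC1=CC=CC(C)(C)CC1=O | starting material
6 | (1S,7R)-3,6,6-trimethyl-8-oxabicyclo[5.1.0]oct-2-en-4-one (α-epoxide across C6–C7) | CC1=C[C@@H]2O[C@@H]2C(C)(C)CC1=O | intermediate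
7 | (4R,5R)-4,5-dihydroxy-2,6,6-trimethylcyclohept-2-en-1-one (trans-diol, C7–OH β, C6–OH α) | O[C@@H]1C=C(C)C(=O)CC(C)(C)[C@H]1O | intermediate
8 | (4R,5R)-diol 7 with both oxygens bridged by a 1,1,3,3-tetraisopropyldisiloxane-1,3-diyl group (trans-fused seven-membered disiloxane) | CC(C)[Si]2(C(C)C)O[C@@H]1C=C(C)C(=O)CC(C)(C)[C@H]1O[Si](C(C)C)(C(C)C)O2 | intermediate
9 | methyl 2-(bromomethyl)prop-2-enoate | C=C(CBr)C(=O)OC | starting material
10 | lithium enolate of 8 (C9a–OLi, C4a=C9a), not isolated | CC(C)[Si]2(C(C)C)O[C@@H]1C=C(C)C(O[Li])=CC(C)(C)[C@H]1O[Si](C(C)C)(C(C)C)O2 | intermediate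
11 | ketone 8 carrying a 2-(methoxycarbonyl)prop-2-en-1-yl group on C4a, side chain β (trans to the C6 oxygen) | CC(C)[Si]2(C(C)C)O[C@@H]1C=C(C)C(=O)[C@H](CC(=C)C(=O)OC)C(C)(C)[C@H]1O[Si](C(C)C)(C(C)C)O2 | intermediate
12 | 9aβ-alcohol of 11 (OH cis to the C4a side chain), methyl ester, not isolated | CC(C)[Si]2(C(C)C)O[C@@H]1C=C(C)[C@H](O)[C@H](CC(=C)C(=O)OC)C(C)(C)[C@H]1O[Si](C(C)C)(C(C)C)O2 | intermediate
13 | cis-fused α-methylene δ-lactone (ring: O on C9a, C2=O, C3=CH2, C4H2, C4a; H4a and H9a both α) | CC(C)[Si]2(C(C)C)O[C@@H]1C=C(C)[C@@H]3OC(=O)C(=C)C[C@@H]3C(C)(C)[C@H]1O[Si](C(C)C)(C(C)C)O2 | intermediate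
14 | cis-fused α-methyl-α,β-unsaturated δ-lactone (C3(Me)=C4 in the ring) | CC(C)[Si]2(C(C)C)O[C@@H]1C=C(C)[C@@H]3OC(=O)C(C)=C[C@@H]3C(C)(C)[C@H]1O[Si](C(C)C)(C(C)C)O2 | intermediate
15 | cis-fused 3-methyl-2-methylene-5,6-dihydro-2H-pyran (exocyclic C2=C1H2, ring oxygen on C9a) | CC(C)[Si]2(C(C)C)O[C@@H]1C=C(C)[C@@H]3OC(=C)C(C)=C[C@@H]3C(C)(C)[C@H]1O[Si](C(C)C)(C(C)C)O2 | intermediate
16 | contact ion pair: cycloheptenyl cation (C9a–C9–C8) carrying the (Z)-chlorodimethylaluminate 2-oxydienolate chain on C4a, not isolated | CC(C)[Si]2(C(C)C)O[C@@H]1C=C(C)[CH+][C@H](/C=C(/C)C(=C)O[Al-](C)(C)Cl)C(C)(C)[C@H]1O[Si](C(C)C)(C(C)C)O2 | intermediate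
17 | (4aS,6R,7R,9aR)-3,5,5,9-tetramethyl-6,7-[(tetraisopropyldisiloxane-1,3-diyl)bis(oxy)]-1,4a,5,6,7,9a-hexahydro-2H-benzo[7]annulen-2-one (cis-fused) | CC(C)[Si]2(C(C)C)O[C@@H]1C=C(C)[C@@H]3CC(=O)C(C)=C[C@@H]3C(C)(C)[C@H]1O[Si](C(C)C)(C(C)C)O2 | intermediate
18 | (4aS,6R,7R,9aR)-6,7-dihydroxy-3,5,5,9-tetramethyl-1,4a,5,6,7,9a-hexahydro-2H-benzo[7]annulen-2-one | O[C@@H]1C=C(C)[C@@H]2CC(=O)C(C)=C[C@@H]2C(C)(C)[C@H]1O | intermediate
19 | (2Z)-2-methylbut-2-enoic 2,4,6-trichlorobenzoic anhydride, not isolated | C/C=C(/C)C(=O)OC(=O)c1c(Cl)cc(Cl)cc1Cl | intermediate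
20 | (4aS,6R,7R,9aR)-6-hydroxy-3,5,5,9-tetramethyl-2-oxo-2,4a,5,6,7,9a-hexahydro-1H-benzo[7]annulen-7-yl (2Z)-2-methylbut-2-enoate | C/C=C(/C)C(=O)O[C@@H]1C=C(C)[C@@H]2CC(=O)C(C)=C[C@@H]2C(C)(C)[C@H]1O | intermediate
21 | (2R,3R)-2,3-dimethyloxirane-2-carboxylic 2,4,6-trichlorobenzoic anhydride, not isolated | O=C(OC(=O)c1c(Cl)cc(Cl)cc1Cl)[C@]1(C)O[C@@H]1C | intermediate
22 | (4aS,6R,7R,9aR)-3,5,5,9-tetramethyl-7-{[(2Z)-2-methylbut-2-enoyl]oxy}-2-oxo-2,4a,5,6,7,9a-hexahydro-1H-benzo[7]annulen-6-yl (2R,3R)-2,3-dimethyloxirane-2-carboxylate | C/C=C(/C)C(=O)O[C@@H]1C=C(C)[C@@H]2CC(=O)C(C)=C[C@@H]2C(C)(C)[C@H]1OC(=O)[C@]1(C)O[C@@H]1C | target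

Total step count: 14. Longest linear sequence: 11 steps (steps 4 to 14, from eucarvone); steps 1 to 3 form the side-chain acid and join at step 14.

Steps most likely to fail

Step 11. The ion pair may collapse at the distal allyl terminus C8 ([3,3] mode), lose a proton to a triene, or lose its facial memory and give the trans ring fusion. The fallback replaces the Lewis-acid ionisation by a zerovalent-palladium 1,3 oxygen-to-carbon alkyl shift through a π-allylpalladium complex with a stabilised enolate (double inversion, net retention). It sets out from lactone 14. Addition of the lithium enolate of methyl acetate (LiN(iPr)2, MeOAc, THF, −78 °C) should give the hemiketal F1. Dehydration (PPTS, toluene, 4 Å MS) should give the (Z)-2-(methoxycarbonylmethylene)dihydropyran F2. Pd(PPh3)4 with dppe (5 mol %) in DMSO at 60 °C should ionise the allylic C9a–O bond and return the β-keto ester enolate to C9a on the oxygen face, giving the bicyclic β-keto ester F3. Krapcho demethoxycarbonylation (LiCl, wet DMSO, 130 °C) then comes back to the route at 17.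

Step 7. Facial selectivity of the enolate alkylation at C4a, next to the quaternary C5, may be poor, or C4a may epimerise under the basic conditions. The fallback replaces substrate control by catalyst control in a decarboxylative allylic alkylation. It sets out from ketone 8 through its enolate 10. O-Acylation with 2-(methoxycarbonyl)allyl chloroformate (TMEDA, THF, −78 °C) should give the allyl enol carbonate F4. Pd2(dba)3 with a chiral trans-cyclohexane-1,2-diamine bis(2-diphenylphosphinobenzamide) ligand (the enantiomer matched to the β face) in toluene at rt should expel CO2 and join the allyl unit to C4a under ligand control, coming back to the route at 11.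

Step 8. Hydride may be delivered to the β face of C9a, since both faces are flanked by a pseudo-axial group, which would lead to a trans-fused lactone and the wrong relay in step 11. The fallback closes the lactone with inversion instead of retention. It sets out from ketone 11. The 9aα-alcohol F5 from the same reduction is saponified (LiOH, THF/H2O) to the hydroxy acid F6. A Mitsunobu lactonisation (PPh3, DIAD, THF, 0 °C) should then close the ring with inversion at C9a, coming back to the route at 13.

Further compounds
F1 | step 11 | hemiketal from 14 and the methyl acetate enolate (C2 bears OH and CH2CO2Me, anomers) | CC(C)[Si]2(C(C)C)O[C@@H]1C=C(C)[C@@H]3OC(O)(CC(=O)OC)C(C)=C[C@@H]3C(C)(C)[C@H]1O[Si](C(C)C)(C(C)C)O2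
F2 | step 11 | cis-fused (Z)-2-(methoxycarbonylmethylene)-3-methyl-5,6-dihydro-2H-pyran | CC(C)[Si]2(C(C)C)O[C@@H]1C=C(C)[C@@H]3O/C(=C\C(=O)OC)C(C)=C[C@@H]3C(C)(C)[C@H]1O[Si](C(C)C)(C(C)C)O2
F3 | step 11 | bicyclic β-keto ester, 17 with CO2Me on C1 (C1 epimers) | CC(C)[Si]2(C(C)C)O[C@@H]1C=C(C)[C@@H]3C(C(=O)OC)C(=O)C(C)=C[C@@H]3C(C)(C)[C@H]1O[Si](C(C)C)(C(C)C)O2
F4 | step 7 | 2-(methoxycarbonyl)allyl enol carbonate of ketone 8 | CC(C)[Si]2(C(C)C)O[C@@H]1C=C(C)C(OC(=O)OCC(=C)C(=O)OC)=CC(C)(C)[C@H]1O[Si](C(C)C)(C(C)C)O2
F5 | step 8 | 9aα-alcohol epimer of 12 (OH trans to the C4a side chain), methyl ester | CC(C)[Si]2(C(C)C)O[C@@H]1C=C(C)[C@@H](O)[C@H](CC(=C)C(=O)OC)C(C)(C)[C@H]1O[Si](C(C)C)(C(C)C)O2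
F6 | step 8 | 9aα-hydroxy acid from F5 | CC(C)[Si]2(C(C)C)O[C@@H]1C=C(C)[C@@H](O)[C@H](CC(=C)C(=O)O)C(C)(C)[C@H]1O[Si](C(C)C)(C(C)C)O2
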